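**Remarks.** Locants follow the isochromanone numbering (C1 lactone carbonyl, O2, C3, C4, C4a, C5 to C8, C8a); the bridge runs from C1' (on C5) to C11' (on O6). The oxirane carbon of 17 forms in both configurations, which is without consequence because it becomes the aldehyde carbon of 19.

## The problem

Chrysomutanin (26) is a (3R)-3-methylisochroman-1-one whose C5 and O6 are bridged by an eleven-carbon chain, so that a 14-membered ansa ring (C5, C1' to C11', O6, C6) is fused across two adjacent arene positions. The chain holds two trisubstituted Z alkenes (C2'=C3', C6'=C7') in a 1,5-relationship, the first allylic to the arene. It ends in the secondary carbinol C10' beside the quaternary C11', which is bound to O6 as a tertiary alkyl aryl ether. The stereocentres C3 (R) and C10' (S) lie on opposite sides of the arene and cannot influence each other, so each must come from the chiral pool or from a reagent. The neryl-type 1,5-diene and the tertiary ether are prone to ionisation and cation–olefin cyclisation in strong acid, and the lactone rules out organolithium and hydride reagents once it is present. Both Z alkenes can isomerise in any allyl–metal intermediate, and the chelated C8 phenol and the C10' hydroxyl must be masked during the metal-mediated steps. The substituents on C5 and C6 are ortho to each other and both bulky, so whichever arrives second meets a hindered site. A late ring closure is possible because C8' is a plain methylene, two carbons from the C10' carbinol and directly bound to the sp2 carbon C7'. A vinyl group on C10' (C9'=C8') can therefore become a C8' alkylborane and be joined to a C7' alkenyl iodide, closing the ring and fixing the second Z alkene in one stereospecific event.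

## Retrosynthesis

**Protecting groups (26 from 25).** Only O8 and O10' need masking. In 25 they are a methoxymethyl ether and a tert-butyldimethylsilyl ether, both of which fall in acidic methanol. Benzyl groups are excluded because hydrogenolysis would reduce the alkenes, and an O8 methyl ether because boron halides would also cleave the tertiary ether. The forward step must avoid acid strong enough to ionise C11' or protonate the diene.

**Ring opening at C7'–C8' (25 from 23 through 24).** The single bond C7'–C8' is cut. Its neighbours are worse places to close the ring: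
- C5–C1' would close through a π-allyl complex at a hindered arene carbon, with the 2'Z geometry at stake.
- O6–C11' would require a macrocyclic substitution at a tertiary carbon.
- Either alkene by metathesis would give no control over a trisubstituted Z geometry in a 14-membered ring.

An sp3–sp2 coupling at C7'–C8' transfers the iodide geometry to the product, and its nucleophile arises in the flask from a vinyl group by hydroboration. The precursor 23 is acyclic and already holds every carbon and both stereocentres. The forward reaction must hydroborate only the monosubstituted alkene and cyclise faster than it oligomerises.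

**Iodoalkene (23 from 22).** The C6'=C7' double bond is cut to aldehyde 22 and an α-iodoethylidene ylide. Hydrometalation–iodination of a but-2-ynyl unit would give the E iodide or regioisomers, whereas the iodo-ylide olefination is known to give (Z)-2-iodoalk-2-enes. The reaction must discriminate the aldehyde from the lactone, which low temperature secures.

**Aryl–allyl bond (22 from 21, from 14 and 20).** Cutting C5–C1' divides the molecule into the arene half 14 and the six-carbon unit 20. The lactone forbids aryl-lithium or Grignard reagents, so the arene is the boronate and the chain the allylic carbonate. The aldehyde is carried as a dimethyl acetal through the basic coupling. The coupling must attack the primary allyl terminus and retain the Z alkene.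

**C1'–C6' unit (20 from 19, 17, 16 and nerol 15).** Nerol supplies C1' to C6' with the Z alkene in place. Its C6=C7 alkene is cleaved by way of the epoxide, so no olefin geometry has to be made.

**Vinyl carbinol (14 from 13 from 12).** The C10'–H bond is cut: the carbinol is made by oxazaborolidine-catalysed reduction of vinyl ketone 12, then silylated. Asymmetric vinyl addition to an aldehyde would need an aldehyde oxidation level that is awkward beside the lactone. In the reduction the quaternary C11' and the vinyl group differ clearly in size.

**Enone and boron (12 from 10 from 9).** Methylenation of the methyl ketone adds C8'. Boron is placed on C5 at the stage of 9, before any alkene exists on the O6 side chain. An arylpalladium bromide at C5 flanked by an O–C–C–CH=CH2 tether would undergo 6-exo Heck cyclisation, whereas the boronate 10 tolerates the following steps.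

**Ether and phenol differentiation (9 from 8, from 6 and 7).** The O6–C11' bond is cut. The tertiary α-bromo ketone 7 brings C9' to C11' with both methyl groups. In diol 6 the C8 hydroxyl is hydrogen-bonded to the lactone carbonyl, so base alkylates O6 first and O8 is protected afterwards.

**Arene (6 from 5 from 4, from 1 and 2).** Demethylation and C5 bromination lead back to the dimethyl ether 4. Cutting C4–C4a and C1–O2 gives 2,4-dimethoxybenzoic acid (1) and (R)-propylene oxide (2), which are joined by a carboxylate-directed C–H alkylation and lactonisation. The acid has only one free ortho position, and the epoxide supplies C3 with its configuration.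

## Roads not taken

**Alternative 1:** The cut would lie in the benzene ring at C4a–C8a, with the C5 chain installed beforehand. Triethylamine would convert the C5-alkylated diketo-dioxinone A1 into the benzodioxinone resorcylate A2 by aldol condensation of C8a onto the C4a ketone and loss of water.
- Merits: the substitution pattern is programmed, so no halogenation and no hindered aryl coupling are needed. O6 emerges free while O8 and the carboxyl are tied in the acetonide, which differentiates the phenols automatically. Conditions are mild.
- Weak points: A1 is a sensitive tricarbonyl compound whose assembly needs a long linear sequence. Its C-allylation with a neryl unit is itself a π-allyl process with the same geometry question. A2 still lacks the lactone, the tertiary ether, C10' and the macrocycle, and the ring would have to close through an sp3–sp3 bond or the tertiary ether, neither well supported.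
- Comparison: this road is better at arene regiocontrol and phenol differentiation. The chosen plan sets against it an arene made in one catalytic step from a commercial acid and a ring closure that also fixes an alkene geometry.

**Alternative 2:** Four arene bonds (C4a–C5, C5–C6, C7–C8, C8–C8a) would be formed at once. Irradiation of diazo ketone A3 would trigger a Wolff rearrangement to a vinylketene, [2+2] addition to the tethered ynol ether, and ring opening and 6π closure of the cyclobutenone to the phenol A4.
- Merits: it has the highest bond count per step, forms arene and macrocycle together, fixes regiochemistry by the polarity of the ynol ether, and delivers O8 as a free phenol with one protecting group in the molecule. After A4 a single deprotection remains, which is shorter than the chosen endgame.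
- Weak points: the ketene–alkyne addition would have to be macrocyclic, where ketene dimerisation competes. The tert-alkyl ethynyl ether in A3 has β-hydrogens and is liable to retro-ene fragmentation near room temperature. The α-alkylated diazo ketone cannot be made by simple diazo transfer. The unsaturated lactone and the 1,5-diene are partners for competing photocycloaddition.
- Comparison: the step-count advantage is real. The chosen plan offsets it with stable intermediates and steps that each have a close analogue.

**Alternative 3:** The cut would be at C4a–C5 and C6–C7 with extrusion of CO2. Heating the 14-membered ynol ether A5 with the bicyclic 2-pyrone A6 would give a [4+2] adduct that loses CO2 to the arene A7.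
- Merits: it is a convergent union of two halves of similar size. The nucleophilic alkyne carbon C5 matches the oxygen-bearing pyrone terminus C4a, and A6 is a short target that already carries C3.
- Weak points: the ring-closure problem is only moved to A5, a 14-membered ring with an ynol ether and two Z alkenes and no arene to act as a turn element. 4-Alkoxy-2-pyrones are sluggish dienes that need strong heating, where the tert-alkyl ynol ether fragments. A7 needs removal of a secondary methoxymethyl ether under more forcing acid.
- Comparison: this road is equal or better in convergence. The chosen plan closes the ring on a robust acyclic precursor and uses no ynol ether.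

Key step: step 17

## Route

Step 1
Reactants: 1 2,4-dimethoxybenzoic acid; 2 (R)-propylene oxide
Product: 4 (3R)-6,8-dimethoxy-3-methylisochroman-1-one, via hydroxy acid 3 (not isolated)
Conditions: Pd(OAc)2 (cat.), N-acetyl-L-tert-leucine (cat.), KOAc, (CF3)2CHOH, 75 °C
Reagents that add atoms: none
Why: Carboxylate-directed ortho C–H palladation by divalent palladium at the only free ortho position, SN2-type opening of the epoxide at its CH2 carbon and lactonisation of 3 give the dihydroisocoumarin (known C–H alkylation/annulation of benzoic acids with terminal epoxides); the C–O bond at the stereocentre of 2 is never broken, so C3 is R.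

Step 2
Reactants: 4 (3R)-6,8-dimethoxy-3-methylisochroman-1-one
Product: 5 (3R)-5-bromo-6,8-dimethoxy-3-methylisochroman-1-one
Conditions: NBS, MeCN, 0 °C to rt
Reagents that add atoms: N-bromosuccinimide, O=C1CCC(=O)N1Br
Why: Electrophilic aromatic bromination; C5 is para to the C8 methoxy and ortho to the C6 methoxy and is less hindered than C7, which lies between the two methoxy groups, as in the bromination of 3,5-dimethoxybenzyl systems.

Step 3
Reactants: 5 (3R)-5-bromo-6,8-dimethoxy-3-methylisochroman-1-one
Product: 6 (3R)-5-bromo-6,8-dihydroxy-3-methylisochroman-1-one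
Conditions: BBr3, CH2Cl2, −78 °C to rt; H2O
Reagents that add atoms: none
Why: Lewis-acid cleavage of both aryl methyl ethers, the standard route to 6,8-dihydroxy dihydroisocoumarins; the aryl bromide, the lactone and C3 are not affected.

Step 4
Reactants: 6 (3R)-5-bromo-6,8-dihydroxy-3-methylisochroman-1-one; 7 3-bromo-3-methylbutan-2-one
Product: 8 (3R)-5-bromo-8-hydroxy-3-methyl-6-[(2-methyl-3-oxobutan-2-yl)oxy]isochroman-1-one
Conditions: K2CO3 (1.1 equiv), DMF, 50 °C
Reagents that add atoms: none
Why: Williamson-type O-alkylation of a phenoxide by a tertiary α-bromo ketone, assisted by the adjacent carbonyl; the C6 hydroxyl is the more acidic and is free, whereas the C8 hydroxyl is hydrogen-bonded to the lactone carbonyl, so one equivalent of base should alkylate O6 only.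

Step 5
Reactants: 8 (3R)-5-bromo-8-hydroxy-3-methyl-6-[(2-methyl-3-oxobutan-2-yl)oxy]isochroman-1-one
Product: 9 (3R)-5-bromo-8-(methoxymethoxy)-3-methyl-6-[(2-methyl-3-oxobutan-2-yl)oxy]isochroman-1-one
Conditions: MOMCl, i-Pr2NEt, CH2Cl2, 0 to 40 °C
Reagents that add atoms: chloromethyl methyl ether, COCCl
Why: Methoxymethylation of the chelated phenol under amine base; ketone and lactone are inert, and the acetal is later removed together with the silyl ether.

Step 6
Reactants: 9 (3R)-5-bromo-8-(methoxymethoxy)-3-methyl-6-[(2-methyl-3-oxobutan-2-yl)oxy]isochroman-1-one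
Product: 10 (3R)-8-(methoxymethoxy)-3-methyl-6-[(2-methyl-3-oxobutan-2-yl)oxy]-5-(4,4,5,5-tetramethyl-1,3,2-dioxaborolan-2-yl)isochroman-1-one
Conditions: B2pin2, Pd2(dba)3 (cat.), 2-dicyclohexylphosphino-2',4',6'-triisopropylbiphenyl (XPhos), KOAc, 1,4-dioxane, 100 °C
Reagents that add atoms: bis(pinacolato)diboron, CC1(C)OB(OC1(C)C)B1OC(C)(C)C(C)(C)O1
Why: Miyaura borylation; the bulky electron-rich biarylphosphine permits oxidative addition and boryl transfer at the doubly ortho-substituted bromide, KOAc is too weak to enolise the ketone for α-arylation, and boron is installed before any alkene exists on the O6 chain so that Heck cyclisation is excluded.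

Step 7
Reactants: 10 (3R)-8-(methoxymethoxy)-3-methyl-6-[(2-methyl-3-oxobutan-2-yl)oxy]-5-(4,4,5,5-tetramethyl-1,3,2-dioxaborolan-2-yl)isochroman-1-one
Product: 12 (3R)-8-(methoxymethoxy)-3-methyl-6-[(2-methyl-3-oxopent-4-en-2-yl)oxy]-5-(4,4,5,5-tetramethyl-1,3,2-dioxaborolan-2-yl)isochroman-1-one, via β-amino ketone 11 (not isolated)
Conditions: (CH2O)n, i-Pr2NH·CF3CO2H, THF, 65 °C
Reagents that add atoms: paraformaldehyde (as formaldehyde), C=O
Why: Mannich condensation at the only enolisable position (the methyl group) with the iminium ion from formaldehyde and diisopropylamine, then elimination of the hindered amine from 11, a known one-pot α-methylenation of methyl ketones to vinyl ketones; the ammonium salt is too weak an acid to cleave the methoxymethyl ether.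

Step 8
Reactants: 12 (3R)-8-(methoxymethoxy)-3-methyl-6-[(2-methyl-3-oxopent-4-en-2-yl)oxy]-5-(4,4,5,5-tetramethyl-1,3,2-dioxaborolan-2-yl)isochroman-1-one
Product: 13 (3R)-6-{[(3S)-3-hydroxy-2-methylpent-4-en-2-yl]oxy}-8-(methoxymethoxy)-3-methyl-5-(4,4,5,5-tetramethyl-1,3,2-dioxaborolan-2-yl)isochroman-1-one
Conditions: (R)-Me-CBS oxazaborolidine [(R)-1-methyl-3,3-diphenyltetrahydro-1H,3H-pyrrolo[1,2-c][1,3,2]oxazaborole] (0.3 equiv), BH3·SMe2, THF, −30 °C; MeOH
Reagents that add atoms: none
Why: Corey–Bakshi–Shibata reduction; the ketone binds the catalyst anti to its larger substituent (the quaternary C11') and the vinyl group acts as the small group, so the R catalyst should deliver hydride to the face that gives the 10'S alcohol by 1,2-reduction, with boronate and lactone untouched at −30 °C.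

Step 9
Reactants: 13 (3R)-6-{[(3S)-3-hydroxy-2-methylpent-4-en-2-yl]oxy}-8-(methoxymethoxy)-3-methyl-5-(4,4,5,5-tetramethyl-1,3,2-dioxaborolan-2-yl)isochroman-1-one
Product: 14 (3R)-6-{[(3S)-3-(tert-butyldimethylsilyloxy)-2-methylpent-4-en-2-yl]oxy}-8-(methoxymethoxy)-3-methyl-5-(4,4,5,5-tetramethyl-1,3,2-dioxaborolan-2-yl)isochroman-1-one
Conditions: TBSOTf, 2,6-lutidine, CH2Cl2, −78 to 0 °C
Reagents that add atoms: tert-butyldimethylsilyl triflate, CC(C)(C)[Si](C)(C)OS(=O)(=O)C(F)(F)F
Why: Silylation of the hindered secondary alcohol with the silyl triflate; the silyl ether withstands the basic palladium steps, the ylide and 9-BBN.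

Step 10
Reactants: 15 nerol [(2Z)-3,7-dimethylocta-2,6-dien-1-ol]
Product: 16 methyl (2Z)-3,7-dimethylocta-2,6-dien-1-yl carbonate
Conditions: ClCO2Me, pyridine, CH2Cl2, 0 °C
Reagents that add atoms: methyl chloroformate, COC(=O)Cl
Why: Acylation of the primary allylic alcohol; the carbonate is the leaving group for the later π-allyl formation and deactivates the C2=C3 alkene towards the peracid.

Step 11
Reactants: 16 methyl (2Z)-3,7-dimethylocta-2,6-dien-1-yl carbonate
Product: 17 methyl (2Z)-5-(3,3-dimethyloxiran-2-yl)-3-methylpent-2-en-1-yl carbonate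
Conditions: mCPBA, CH2Cl2, −20 to 0 °C
Reagents that add atoms: 3-chloroperbenzoic acid, OOC(=O)c1cccc(Cl)c1
Why: Prilezhaev epoxidation; the remote trisubstituted C6=C7 alkene is more electron-rich than the alkene bearing the allylic carbonate, the known site selectivity of neryl and geranyl esters.

Step 12
Reactants: 17 methyl (2Z)-5-(3,3-dimethyloxiran-2-yl)-3-methylpent-2-en-1-yl carbonate
Product: 19 methyl (2Z)-3-methyl-6-oxohex-2-en-1-yl carbonate, via vicinal diol 18 (not isolated)
Conditions: H5IO6, THF–H2O, 0 °C
Reagents that add atoms: none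
Why: Periodic acid opens the epoxide to diol 18 and cleaves it (Malaprade glycol cleavage) to the C6 aldehyde and acetone; the Z alkene and the carbonate are not touched.

Step 13
Reactants: 19 methyl (2Z)-3-methyl-6-oxohex-2-en-1-yl carbonate
Product: 20 methyl (2Z)-6,6-dimethoxy-3-methylhex-2-en-1-yl carbonate
Conditions: HC(OMe)3, MeOH, pyridinium p-toluenesulfonate (cat.), rt
Reagents that add atoms: trimethyl orthoformate, COC(OC)OC; methanol, CO
Why: Acid-catalysed acetalisation; the masked aldehyde cannot undergo aldol reactions under the basic coupling conditions.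

Step 14
Reactants: 14 (3R)-6-{[(3S)-3-(tert-butyldimethylsilyloxy)-2-methylpent-4-en-2-yl]oxy}-8-(methoxymethoxy)-3-methyl-5-(4,4,5,5-tetramethyl-1,3,2-dioxaborolan-2-yl)isochroman-1-one; 20 methyl (2Z)-6,6-dimethoxy-3-methylhex-2-en-1-yl carbonate
Product: 21 (3R)-6-{[(3S)-3-(tert-butyldimethylsilyloxy)-2-methylpent-4-en-2-yl]oxy}-5-[(2Z)-6,6-dimethoxy-3-methylhex-2-en-1-yl]-8-(methoxymethoxy)-3-methylisochroman-1-one
Conditions: Pd(PPh3)4 (cat.), K2CO3, THF–H2O, 60 °C
Reagents that add atoms: none
Why: Allyl–aryl Suzuki–Miyaura coupling: zerovalent palladium ionises the carbonate to a neryl π-allyl complex, the boronate transmetalates and reductive elimination occurs at the less substituted allyl terminus; loss of the Z geometry would need a σ-allyl complex on the tertiary carbon, so retention is expected as in known couplings of neryl electrophiles with arylmetals.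

Step 15
Reactants: 21 (3R)-6-{[(3S)-3-(tert-butyldimethylsilyloxy)-2-methylpent-4-en-2-yl]oxy}-5-[(2Z)-6,6-dimethoxy-3-methylhex-2-en-1-yl]-8-(methoxymethoxy)-3-methylisochroman-1-one
Product: 22 (3R)-6-{[(3S)-3-(tert-butyldimethylsilyloxy)-2-methylpent-4-en-2-yl]oxy}-8-(methoxymethoxy)-3-methyl-5-[(2Z)-3-methyl-6-oxohex-2-en-1-yl]isochroman-1-one
Conditions: AcOH–THF–H2O (3:1:1), rt
Reagents that add atoms: water, O
Why: Mild acetal hydrolysis; the dimethyl acetal of an aliphatic aldehyde hydrolyses far faster than the formaldehyde-derived methoxymethyl ether or the hindered secondary silyl ether.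

Step 16
Reactants: 22 (3R)-6-{[(3S)-3-(tert-butyldimethylsilyloxy)-2-methylpent-4-en-2-yl]oxy}-8-(methoxymethoxy)-3-methyl-5-[(2Z)-3-methyl-6-oxohex-2-en-1-yl]isochroman-1-one
Product: 23 (3R)-6-{[(3S)-3-(tert-butyldimethylsilyloxy)-2-methylpent-4-en-2-yl]oxy}-5-[(2Z,6Z)-7-iodo-3-methylocta-2,6-dien-1-yl]-8-(methoxymethoxy)-3-methylisochroman-1-one
Conditions: EtPPh3I, n-BuLi, THF, rt; I2, −78 °C; NaN(SiMe3)2, −78 to −20 °C; then 22
Reagents that add atoms: ethyltriphenylphosphonium iodide, CC[P+](c1ccccc1)(c1ccccc1)c1ccccc1.[I-]; iodine, II
Why: Wittig olefination with the α-iodo ylide Ph3P=C(I)CH3 (Stork–Zhao type), which gives (Z)-2-iodoalk-2-enes from aliphatic aldehydes under kinetic control; the aldehyde reacts at low temperature while the lactone is inert.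

Step 17
Reactants: 23 (3R)-6-{[(3S)-3-(tert-butyldimethylsilyloxy)-2-methylpent-4-en-2-yl]oxy}-5-[(2Z,6Z)-7-iodo-3-methylocta-2,6-dien-1-yl]-8-(methoxymethoxy)-3-methylisochroman-1-one
Product: 25 O8-methoxymethyl O10'-tert-butyldimethylsilyl ether of chrysomutanin (3R,10'S,2'Z,6'Z), via B-alkyl borane 24 (not isolated)
Conditions: 9-BBN (9-borabicyclo[3.3.1]nonane dimer), THF, rt; then slow addition to Pd(dppf)Cl2 (cat.), AsPh3, Cs2CO3, DMF–THF–H2O, 45 °C, ca. 1 mM
Reagents that add atoms: none
Why: 9-BBN should add only to the monosubstituted C8'=C9' alkene, with boron on the terminal C8' away from the allylic silyloxy group, because the two trisubstituted alkenes, the iodoalkene and the lactone do not react at room temperature; this gives 24. Zerovalent palladium formed from Pd(dppf)Cl2 inserts into the C7'–I bond with retention, the base-activated primary alkylborane transmetalates, and reductive elimination joins C7' to C8'. The closest known reaction type is the B-alkyl Suzuki–Miyaura macrocyclisation of an alkylborane onto an alkenyl iodide. The 14-membered ring closes end to end: intramolecular transmetalation gives a 15-membered palladacycle and reductive elimination contracts it to the ring. No stereocentre is formed; the 6'Z geometry follows from the stereoretentive palladium cycle, and C10' is untouched because boron sits on C8', too far for β-alkoxy elimination. The step needs chemoselective hydroboration, secured by the single vinyl group, and cyclisation ahead of bimolecular coupling, secured by slow addition at high dilution. The ortho-disposed C5 and O6 arms and the two Z alkenes bring the chain ends together, and the wide bite angle of dppf with AsPh3 favours reductive elimination over β-hydride loss.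

Step 18
Reactants: 25 O8-methoxymethyl O10'-tert-butyldimethylsilyl ether of chrysomutanin
Product: 26 chrysomutanin
Conditions: HCl (1.25 M in MeOH), 0 °C to rt
Reagents that add atoms: none
Why: Acid-catalysed transacetalisation removes the methoxymethyl group (assisted by the neighbouring lactone carbonyl) and methanolysis removes the silyl ether in one operation; mild acid in methanol should leave the tertiary ether, the 1,5-diene and both stereocentres intact.

## Compound list

1 | 2,4-dimethoxybenzoic acid | COc1ccc(C(=O)O)c(OC)c1 | starting material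
2 | (R)-propylene oxide | C[C@@H]1CO1 | starting material
3 | 2-[(2R)-2-hydroxypropyl]-4,6-dimethoxybenzoic acid (not isolated) | COc1cc(OC)c(C(=O)O)c(C[C@@H](C)O)c1 | intermediate
4 | (3R)-6,8-dimethoxy-3-methylisochroman-1-one | COc1cc(OC)c2c(c1)C[C@@H](C)OC2=O | intermediate
5 | (3R)-5-bromo-6,8-dimethoxy-3-methylisochroman-1-one | COc1cc(OC)c2c(c1Br)C[C@@H](C)OC2=O | intermediate
6 | (3R)-5-bromo-6,8-dihydroxy-3-methylisochroman-1-one | Oc1cc(O)c2c(c1Br)C[C@@H](C)OC2=O | intermediate
7 | 3-bromo-3-methylbutan-2-one | CC(=O)C(C)(C)Br | starting material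
8 | (3R)-5-bromo-8-hydroxy-3-methyl-6-[(2-methyl-3-oxobutan-2-yl)oxy]isochroman-1-one | CC(=O)C(C)(C)Oc1cc(O)c2c(c1Br)C[C@@H](C)OC2=O | intermediate
9 | (3R)-5-bromo-8-(methoxymethoxy)-3-methyl-6-[(2-methyl-3-oxobutan-2-yl)oxy]isochroman-1-one | CC(=O)C(C)(C)Oc1cc(OCOC)c2c(c1Br)C[C@@H](C)OC2=O | intermediate
10 | C5 pinacol boronate of the methyl ketone: (3R)-8-(methoxymethoxy)-3-methyl-6-[(2-methyl-3-oxobutan-2-yl)oxy]-5-(4,4,5,5-tetramethyl-1,3,2-dioxaborolan-2-yl)isochroman-1-one | CC(=O)C(C)(C)Oc1cc(OCOC)c2c(c1B3OC(C)(C)C(C)(C)O3)C[C@@H](C)OC2=O | intermediate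
11 | β-(diisopropylamino) ketone: (3R)-6-{[5-(diisopropylamino)-2-methyl-3-oxopentan-2-yl]oxy} analogue of 10 (not isolated) | CC(C)N(CCC(=O)C(C)(C)Oc1cc(OCOC)c2c(c1B3OC(C)(C)C(C)(C)O3)C[C@@H](C)OC2=O)C(C)C | intermediate
12 | vinyl ketone: (3R)-8-(methoxymethoxy)-3-methyl-6-[(2-methyl-3-oxopent-4-en-2-yl)oxy]-5-(4,4,5,5-tetramethyl-1,3,2-dioxaborolan-2-yl)isochroman-1-one | C=CC(=O)C(C)(C)Oc1cc(OCOC)c2c(c1B3OC(C)(C)C(C)(C)O3)C[C@@H](C)OC2=O | intermediate
13 | (3R)-6-{[(3S)-3-hydroxy-2-methylpent-4-en-2-yl]oxy}-8-(methoxymethoxy)-3-methyl-5-(4,4,5,5-tetramethyl-1,3,2-dioxaborolan-2-yl)isochroman-1-one | CC(C)(Oc1cc(OCOC)c2c(c1B3OC(C)(C)C(C)(C)O3)C[C@@H](C)OC2=O)[C@@H](O)C=C | intermediate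
14 | tert-butyldimethylsilyl ether of 13 | CC(C)(Oc1cc(OCOC)c2c(c1B3OC(C)(C)C(C)(C)O3)C[C@@H](C)OC2=O)[C@@H](O[Si](C)(C)C(C)(C)C)C=C | intermediate
15 | nerol, (2Z)-3,7-dimethylocta-2,6-dien-1-ol | CC(C)=CCC/C(C)=C\CO | starting material
16 | methyl (2Z)-3,7-dimethylocta-2,6-dien-1-yl carbonate | CC(C)=CCC/C(C)=C\COC(=O)OC | intermediate
17 | methyl (2Z)-5-(3,3-dimethyloxiran-2-yl)-3-methylpent-2-en-1-yl carbonate (both oxirane configurations) | CC1(C)OC1CC/C(C)=C\COC(=O)OC | intermediate
18 | methyl (2Z)-6,7-dihydroxy-3,7-dimethyloct-2-en-1-yl carbonate (not isolated) | CC(C)(O)C(O)CC/C(C)=C\COC(=O)OC | intermediate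
19 | methyl (2Z)-3-methyl-6-oxohex-2-en-1-yl carbonate | O=CCC/C(C)=C\COC(=O)OC | intermediate
20 | methyl (2Z)-6,6-dimethoxy-3-methylhex-2-en-1-yl carbonate | COC(OC)CC/C(C)=C\COC(=O)OC | intermediate
21 | (3R)-6-{[(3S)-3-(tert-butyldimethylsilyloxy)-2-methylpent-4-en-2-yl]oxy}-5-[(2Z)-6,6-dimethoxy-3-methylhex-2-en-1-yl]-8-(methoxymethoxy)-3-methylisochroman-1-one | COC(OC)CC/C(C)=C\Cc1c(OC(C)(C)[C@@H](O[Si](C)(C)C(C)(C)C)C=C)cc(OCOC)c2c1C[C@@H](C)OC2=O | intermediate
22 | C6' aldehyde: the 5-[(2Z)-3-methyl-6-oxohex-2-en-1-yl] analogue of 21 | O=CCC/C(C)=C\Cc1c(OC(C)(C)[C@@H](O[Si](C)(C)C(C)(C)C)C=C)cc(OCOC)c2c1C[C@@H](C)OC2=O | intermediate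
23 | seco iodide: the 5-[(2Z,6Z)-7-iodo-3-methylocta-2,6-dien-1-yl] analogue of 21 | C/C(I)=C/CC/C(C)=C\Cc1c(OC(C)(C)[C@@H](O[Si](C)(C)C(C)(C)C)C=C)cc(OCOC)c2c1C[C@@H](C)OC2=O | intermediate
24 | C8' B-alkyl-9-borabicyclo[3.3.1]nonane from 23 (not isolated) | C/C(I)=C/CC/C(C)=C\Cc1c(OC(C)(C)[C@@H](O[Si](C)(C)C(C)(C)C)CCB3C4CCCC3CCC4)cc(OCOC)c2c1C[C@@H](C)OC2=O | intermediate
25 | O8-methoxymethyl O10'-tert-butyldimethylsilyl ether of chrysomutanin (3R,10'S,2'Z,6'Z) | C/C1=C/Cc2c(cc(OCOC)c3c2C[C@@H](C)OC3=O)OC(C)(C)[C@@H](O[Si](C)(C)C(C)(C)C)CC/C(C)=C\CC1 | intermediate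
26 | chrysomutanin (3R,10'S,2'Z,6'Z) | C/C1=C/Cc2c(cc(O)c3c2C[C@@H](C)OC3=O)OC(C)(C)[C@@H](O)CC/C(C)=C\CC1 | target

## Step count and least certain steps

Total: 18 steps. Longest linear sequence: 14 steps (steps 1 to 9 and 14 to 18, from 2,4-dimethoxybenzoic acid). The nerol branch contributes steps 10 to 13.

**Step 17 (key step).** The most likely failure is slow transmetalation of the alkylborane, which sits beside a silyloxy-bearing carbon and a quaternary centre. At high dilution the alkenylpalladium iodide is then lost by hydrodeiodination, the borane by protodeboronation, and bimolecular coupling gains on ring closure. The fallback sets out from 23 and returns to 25: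
- hydroboration with 9-BBN and oxidation with NaBO3·4H2O would give the C8' primary alcohol F1;
- I2, PPh3 and imidazole would give the primary iodide F2;
- zinc dust with LiCl in THF inserts into the alkyl C–I bond at room temperature, where the alkenyl iodide is inert, giving the alkylzinc iodide F3;
- F3 would be closed by Pd(dppf)Cl2 at high dilution in a base-free intramolecular Negishi coupling to 25.

**Step 14.** The boronate 14 is flanked by the C4 methylene and the bulky O6 ether, so transmetalation may be slow. Protodeboronation would then compete, and the long-lived π-allyl complex could partly lose the 2'Z geometry by syn–anti exchange. The fallback moves the union to the compact boronate 10 and returns at 21: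
- 10 and 20 are coupled under the conditions of step 14 to the methyl ketone F4;
- methylenation as in step 7 (through the β-amino ketone F5) gives the enone F6;
- oxazaborolidine reduction as in step 8 gives the carbinol F7;
- silylation as in step 9 gives 21.

**Step 8.** Facial selectivity may be poor if the vinyl group and the quaternary carbon are not differentiated well enough, or if the aryloxy oxygen competes for the borane. The sense can be corrected with the other catalyst enantiomer, but not the magnitude. The fallback sets out from 12 and returns to 13: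
- NaBH4 with CeCl3·7H2O would give the mixture of C10' epimers F8;
- Sharpless kinetic resolution with Ti(OiPr)4, L-(+)-diisopropyl tartrate and t-BuOOH at −20 °C would epoxidise the 10'R epimer to the epoxy alcohol F9 and leave the 10'S alcohol 13. The pinacol boronate is expected to tolerate the non-basic hydroperoxide.

**Step 4.** Elimination of HBr from the tertiary bromide may outrun substitution, because the phenoxide is hindered by the ortho bromine and weakly nucleophilic. The fallback sets out from 6 and returns to 8:
- copper-catalysed propargylation (CuCl2, DBU, 2-methylbut-3-yn-2-yl methyl carbonate, MeCN) would give the 1,1-dimethylpropargyl ether F10;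
- Markovnikov hydration (HgSO4, dilute H2SO4, aqueous acetone) would give the methyl ketone 8.

**Step 18.** Desilylation of the hindered secondary silyl ether may be slow, and the prolonged acid exposure could lead to cation–olefin cyclisation of the 1,5-diene or ionisation of the tertiary ether. The fallback sets out from 25 and returns to 26:
- HF·pyridine in THF–pyridine would remove the silyl group to the methoxymethyl ether F11;
- a brief treatment with dilute HCl in MeOH at 0 °C would then cleave the labile peri methoxymethyl ether to 26.

## Further compounds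

F1 | step 17 | C8' primary alcohol from 23 | C/C(I)=C/CC/C(C)=C\Cc1c(OC(C)(C)[C@@H](O[Si](C)(C)C(C)(C)C)CCO)cc(OCOC)c2c1C[C@@H](C)OC2=O
F2 | step 17 | C8' primary iodide | C/C(I)=C/CC/C(C)=C\Cc1c(OC(C)(C)[C@@H](O[Si](C)(C)C(C)(C)C)CCI)cc(OCOC)c2c1C[C@@H](C)OC2=O
F3 | step 17 | C8' alkylzinc iodide | C/C(I)=C/CC/C(C)=C\Cc1c(OC(C)(C)[C@@H](O[Si](C)(C)C(C)(C)C)CC[Zn]I)cc(OCOC)c2c1C[C@@H](C)OC2=O
F4 | step 14 | (3R)-5-[(2Z)-6,6-dimethoxy-3-methylhex-2-en-1-yl]-8-(methoxymethoxy)-3-methyl-6-[(2-methyl-3-oxobutan-2-yl)oxy]isochroman-1-one | COC(OC)CC/C(C)=C\Cc1c(OC(C)(C)C(C)=O)cc(OCOC)c2c1C[C@@H](C)OC2=O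
F5 | step 14 | β-(diisopropylamino) ketone from F4 | COC(OC)CC/C(C)=C\Cc1c(OC(C)(C)C(=O)CCN(C(C)C)C(C)C)cc(OCOC)c2c1C[C@@H](C)OC2=O
F6 | step 14 | vinyl ketone from F4 | COC(OC)CC/C(C)=C\Cc1c(OC(C)(C)C(=O)C=C)cc(OCOC)c2c1C[C@@H](C)OC2=O
F7 | step 14 | (10'S)-vinyl carbinol from F6 | COC(OC)CC/C(C)=C\Cc1c(OC(C)(C)[C@@H](O)C=C)cc(OCOC)c2c1C[C@@H](C)OC2=O
F8 | step 8 | mixture of C10' epimers of 13 | CC(C)(Oc1cc(OCOC)c2c(c1B3OC(C)(C)C(C)(C)O3)C[C@@H](C)OC2=O)C(O)C=C
F9 | step 8 | (9'R,10'R)-epoxy alcohol from the 10'R epimer | CC(C)(Oc1cc(OCOC)c2c(c1B3OC(C)(C)C(C)(C)O3)C[C@@H](C)OC2=O)[C@H](O)[C@H]1CO1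
F10 | step 4 | (3R)-5-bromo-8-hydroxy-3-methyl-6-[(2-methylbut-3-yn-2-yl)oxy]isochroman-1-one | C#CC(C)(C)Oc1cc(O)c2c(c1Br)C[C@@H](C)OC2=O
F11 | step 18 | O8-methoxymethyl ether of chrysomutanin | C/C1=C/Cc2c(cc(OCOC)c3c2C[C@@H](C)OC3=O)OC(C)(C)[C@@H](O)CC/C(C)=C\CC1
A1 | alternative 1 | C5-alkylated diketo-dioxinone: 2,2-dimethyl-1,3-dioxin-4-one with a 2,4-dioxo side chain bearing the silylated (2Z,6Z)-dienyl chain on the carbon between the ketones and ending in the (R)-2-silyloxypropyl group | CC1(C)OC(=O)C=C(CC(=O)C(C/C=C(C)\CC/C=C(C)\CO[Si](c2ccccc2)(c2ccccc2)C(C)(C)C)C(=O)C[C@@H](C)O[Si](C)(C)C(C)(C)C)O1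
A2 | alternative 1 | benzodioxinone resorcylate with free O6 phenol, C5 dienyl chain and (R)-2-silyloxypropyl group on C4a | CC(C)(C)[Si](c1ccccc1)(c1ccccc1)OC/C(C)=C\CC/C(C)=C\Cc1c(O)cc2OC(C)(C)OC(=O)c2c1C[C@@H](C)O[Si](C)(C)C(C)(C)C
A3 | alternative 2 | diazo ketone: (6R)-6-methyl-5,6-dihydropyran-2-one acylated at C4 by a 2-diazoacyl chain that ends in the C10' methoxymethyl ether and the tert-alkyl ethynyl ether | C#COC(C)(C)[C@@H](OCOC)CC/C(C)=C\CC/C(C)=C\CC(=[N+]=[N-])C(=O)C1=CC(=O)O[C@H](C)C1
A4 | alternative 2 | C10' methoxymethyl ether of chrysomutanin | C/C1=C/Cc2c(cc(O)c3c2C[C@@H](C)OC3=O)OC(C)(C)[C@@H](OCOC)CC/C(C)=C\CC1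
A5 | alternative 3 | 14-membered cyclic ynol ether (C5≡C6–O6 to C1', 10'S methoxymethyl ether, 2'Z,6'Z) | C/C1=C/CC#COC(C)(C)[C@@H](OCOC)CC/C(C)=C\CC1
A6 | alternative 3 | (7R)-4-(methoxymethoxy)-7-methyl-7,8-dihydropyrano[4,3-b]pyran-2,5-dione | O=C1C=C(OCOC)C2=C(O1)C[C@@H](C)OC2=O
A7 | alternative 3 | bis(methoxymethyl) ether of chrysomutanin | C/C1=C/Cc2c(cc(OCOC)c3c2C[C@@H](C)OC3=O)OC(C)(C)[C@@H](OCOC)CC/C(C)=C\CC1
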